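**Retrosynthetic overview**
1. The target is unmasked last: fluoride removal of a TIPS ether on the benzylic carbinol, then hydrogenolysis of two aryl benzyl ethers.
2. The tetrahydrofuran (second and final ring) comes from Mitsunobu cyclodehydration of a 2,3-disubstituted butane-1,4-diol, obtained by LiAlH4 reduction of a trans-3-benzyl-4-substituted γ-butyrolactone (first ring, temporary).
3. The benzyl group on that lactone is attached by trans-selective enolate alkylation with 4-benzyloxy-3,5-dimethoxybenzyl bromide.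
4. The lactone arises from a pentenol by alkene cleavage to a lactol and oxidation; the pentenol comes from reductive removal of an oxazolidinone auxiliary.
5. Key C–C bond (carbinol carbon to ring carbon, both stereocentres at once): intermolecular Evans syn aldol of (S)-4-benzyl-3-(pent-4-enoyl)oxazolidin-2-one with O-benzylsyringaldehyde; both aryl units derive from syringaldehyde.

Assumption: syringaldehyde, (S)-4-benzyloxazolidin-2-one and pent-4-enoyl chloride count as cheap commercial starting materials.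

**Route**

Step 1
Reactants: 1 syringaldehyde (4-hydroxy-3,5-dimethoxybenzaldehyde)
Product: 2 4-(benzyloxy)-3,5-dimethoxybenzaldehyde
Conditions: BnBr, K2CO3, DMF, 60 °C
Reagents that add atoms: benzyl bromide, BrCc1ccccc1
Why: Williamson O-alkylation of the only acidic site gives a benzyl ether that survives every basic, hydride and enolate step and is removed at the end under neutral conditions.

Step 2
Reactants: 2 4-(benzyloxy)-3,5-dimethoxybenzaldehyde
Product: 3 [4-(benzyloxy)-3,5-dimethoxyphenyl]methanol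
Conditions: NaBH4, MeOH/THF, 0 °C
Reagents that add atoms: none
Why: Borohydride reduction of the aryl aldehyde to the primary benzylic alcohol is chemoselective because nothing else in the molecule is reducible.

Step 3
Reactants: 3 [4-(benzyloxy)-3,5-dimethoxyphenyl]methanol
Product: 4 2-(benzyloxy)-5-(bromomethyl)-1,3-dimethoxybenzene
Conditions: PBr3, CH2Cl2, 0 °C (used freshly prepared)
Reagents that add atoms: phosphorus tribromide, BrP(Br)Br
Why: Alcohol-to-bromide conversion with PBr3 (SN2 on the phosphite ester) is standard for alkoxy-substituted benzylic alcohols, and the aryl benzyl ether tolerates the short cold exposure.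

Step 4
Reactants: 5 (S)-4-benzyloxazolidin-2-one; 6 pent-4-enoyl chloride
Product: 8 (S)-4-benzyl-3-(pent-4-enoyl)oxazolidin-2-one, via N-lithio oxazolidinone 7 (not isolated)
Conditions: n-BuLi, THF, −78 °C; then 6, −78 → 0 °C
Reagents that add atoms: none
Why: N-acylation of the lithiated oxazolidinone with an acid chloride is the standard Evans imide formation and leaves the auxiliary stereocentre untouched.

Step 5
Reactants: 8 (S)-4-benzyl-3-(pent-4-enoyl)oxazolidin-2-one; 2 4-(benzyloxy)-3,5-dimethoxybenzaldehyde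
Product: 11 (S)-4-benzyl-3-[(S)-2-[(S)-[4-(benzyloxy)-3,5-dimethoxyphenyl](hydroxy)methyl]pent-4-enoyl]oxazolidin-2-one, via Z-boron enolate 9 (not isolated), via boron aldolate 10 (not isolated)
Conditions: n-Bu2BOTf, i-Pr2NEt, CH2Cl2, 0 °C; then 2, −78 → 0 °C; then pH 7 buffer, MeOH, 30% H2O2, 0 °C
Reagents that add atoms: none
Why: In this Evans syn aldol the Z-boron enolate reacts through a closed Zimmerman–Traxler chair, with the aldehyde adding to the enolate face opposite the auxiliary benzyl group in the dipole-minimised rotamer, so the (S)-auxiliary sets the alpha carbon and the carbinol carbon as the (S,S) syn pair, typically above 95:5.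

Step 6
Reactants: 11 (S)-4-benzyl-3-[(S)-2-[(S)-[4-(benzyloxy)-3,5-dimethoxyphenyl](hydroxy)methyl]pent-4-enoyl]oxazolidin-2-one
Product: 12 (S)-4-benzyl-3-[(S)-2-[(S)-[4-(benzyloxy)-3,5-dimethoxyphenyl][(triisopropylsilyl)oxy]methyl]pent-4-enoyl]oxazolidin-2-one
Conditions: TIPSOTf, 2,6-lutidine, CH2Cl2, 0 °C → rt
Reagents that add atoms: triisopropylsilyl trifluoromethanesulfonate, CC(C)[Si](OS(=O)(=O)C(F)(F)F)(C(C)C)C(C)C
Why: Silyl triflate silylation with a hindered base protects the benzylic alcohol without retro-aldol, and TIPS is chosen because it does not migrate to a neighbouring primary alkoxide and withstands the later hydride, enolate and Mitsunobu steps.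

Step 7
Reactants: 12 (S)-4-benzyl-3-[(S)-2-[(S)-[4-(benzyloxy)-3,5-dimethoxyphenyl][(triisopropylsilyl)oxy]methyl]pent-4-enoyl]oxazolidin-2-one
Product: 13 (R)-2-[(S)-[4-(benzyloxy)-3,5-dimethoxyphenyl][(triisopropylsilyl)oxy]methyl]pent-4-en-1-ol
Conditions: LiBH4, H2O (1 equiv), Et2O/THF, 0 °C → rt
Reagents that add atoms: none
Why: Reductive cleavage of the imide occurs at the more electrophilic exocyclic carbonyl, releasing the recoverable auxiliary and the primary alcohol without epimerising the adjacent stereocentre (its descriptor changes to R only through ligand priorities).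

Step 8
Reactants: 13 (R)-2-[(S)-[4-(benzyloxy)-3,5-dimethoxyphenyl][(triisopropylsilyl)oxy]methyl]pent-4-en-1-ol
Product: 16 (4R)-4-[(S)-[4-(benzyloxy)-3,5-dimethoxyphenyl][(triisopropylsilyl)oxy]methyl]tetrahydrofuran-2-ol (both anomers), via triol 14 (not isolated), via hydroxy aldehyde 15 (not isolated)
Conditions: OsO4 (2 mol%), NaIO4, 2,6-lutidine, 1,4-dioxane/H2O, rt
Reagents that add atoms: osmium tetroxide, O=[Os](=O)(=O)=O (transfers the oxygen); sodium periodate, [Na+].[O-]I(=O)(=O)=O (stoichiometric oxygen source that regenerates it)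
Why: In this Lemieux–Johnson oxidation the only alkene is dihydroxylated and cleaved, and the aldehyde is trapped by the 1,4-related primary hydroxyl as a five-membered lactol whose anomeric centre is irrelevant because it is oxidised next.

Step 9
Reactants: 16 (4R)-4-[(S)-[4-(benzyloxy)-3,5-dimethoxyphenyl][(triisopropylsilyl)oxy]methyl]tetrahydrofuran-2-ol
Product: 17 (R)-4-[(S)-[4-(benzyloxy)-3,5-dimethoxyphenyl][(triisopropylsilyl)oxy]methyl]dihydrofuran-2(3H)-one
Conditions: (n-Pr4N)RuO4 (5 mol%), N-methylmorpholine N-oxide, 4 Å molecular sieves, CH2Cl2, rt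
Reagents that add atoms: none
Why: Ley–Griffith oxidation converts the lactol into the γ-lactone under neutral conditions that leave the silyl ether, benzyl ether and electron-rich arene alone.

Step 10
Reactants: 17 (R)-4-[(S)-[4-(benzyloxy)-3,5-dimethoxyphenyl][(triisopropylsilyl)oxy]methyl]dihydrofuran-2(3H)-one; 4 2-(benzyloxy)-5-(bromomethyl)-1,3-dimethoxybenzene
Product: 19 (3R,4R)-3-[4-(benzyloxy)-3,5-dimethoxybenzyl]-4-[(S)-[4-(benzyloxy)-3,5-dimethoxyphenyl][(triisopropylsilyl)oxy]methyl]dihydrofuran-2(3H)-one, via potassium enolate 18 (not isolated)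
Conditions: KN(SiMe3)2, THF, −78 °C; then 4, −78 → −40 °C
Reagents that add atoms: none
Why: In this lactone enolate alkylation (SN2 on a reactive benzylic bromide) the electrophile approaches the face opposite the bulky C4 substituent, setting the new C3 centre trans (3R).

Step 11
Reactants: 19 (3R,4R)-3-[4-(benzyloxy)-3,5-dimethoxybenzyl]-4-[(S)-[4-(benzyloxy)-3,5-dimethoxyphenyl][(triisopropylsilyl)oxy]methyl]dihydrofuran-2(3H)-one
Product: 20 (2R,3R)-2-[4-(benzyloxy)-3,5-dimethoxybenzyl]-3-[(S)-[4-(benzyloxy)-3,5-dimethoxyphenyl][(triisopropylsilyl)oxy]methyl]butane-1,4-diol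
Conditions: LiAlH4, THF, 0 °C
Reagents that add atoms: none
Why: Hydride reduction of the lactone gives the 1,4-diol without touching any stereocentre, and TIPS and aryl benzyl ethers are stable to LiAlH4 at 0 °C.

Step 12
Reactants: 20 (2R,3R)-2-[4-(benzyloxy)-3,5-dimethoxybenzyl]-3-[(S)-[4-(benzyloxy)-3,5-dimethoxyphenyl][(triisopropylsilyl)oxy]methyl]butane-1,4-diol
Product: 21 [(S)-[4-(benzyloxy)-3,5-dimethoxyphenyl][(3R,4R)-4-[4-(benzyloxy)-3,5-dimethoxybenzyl]tetrahydrofuran-3-yl]methoxy]triisopropylsilane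
Conditions: PPh3, diisopropyl azodicarboxylate, THF, 0 °C → rt
Reagents that add atoms: none
Why: In this Mitsunobu cyclodehydration one primary hydroxyl is activated as an alkoxyphosphonium ion and displaced by the other in a 5-exo-tet closure at a non-stereogenic CH2, so both ring stereocentres are untouched and the silyl group keeps the benzylic oxygen from competing.

Step 13
Reactants: 21 [(S)-[4-(benzyloxy)-3,5-dimethoxyphenyl][(3R,4R)-4-[4-(benzyloxy)-3,5-dimethoxybenzyl]tetrahydrofuran-3-yl]methoxy]triisopropylsilane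
Product: 22 (S)-[4-(benzyloxy)-3,5-dimethoxyphenyl][(3R,4R)-4-[4-(benzyloxy)-3,5-dimethoxybenzyl]tetrahydrofuran-3-yl]methanol
Conditions: n-Bu4NF, THF, rt → 40 °C
Reagents that add atoms: none
Why: Fluoride desilylation, driven by the Si–F bond, frees the carbinol with retention and without the acid that would ionise this electron-rich benzylic alcohol.

Step 14
Reactants: 22 (S)-[4-(benzyloxy)-3,5-dimethoxyphenyl][(3R,4R)-4-[4-(benzyloxy)-3,5-dimethoxybenzyl]tetrahydrofuran-3-yl]methanol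
Product: 23 (S)-(4-hydroxy-3,5-dimethoxyphenyl)[(3R,4R)-4-(4-hydroxy-3,5-dimethoxybenzyl)tetrahydrofuran-3-yl]methanol (target)
Conditions: H2 (1 atm), 10% Pd/C, EtOAc, rt, stopped at full conversion
Reagents that add atoms: none
Why: Catalytic hydrogenolysis cleaves the two aryl benzyl ethers much faster than the benzylic C–OH bond and does so under neutral conditions, liberating both phenols without disturbing any stereocentre.

**Compound list**
1 | syringaldehyde (4-hydroxy-3,5-dimethoxybenzaldehyde) | COc1cc(C=O)cc(OC)c1O | starting material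
2 | 4-(benzyloxy)-3,5-dimethoxybenzaldehyde | COc1cc(C=O)cc(OC)c1OCc1ccccc1 | intermediate
3 | [4-(benzyloxy)-3,5-dimethoxyphenyl]methanol | COc1cc(CO)cc(OC)c1OCc1ccccc1 | intermediate
4 | 2-(benzyloxy)-5-(bromomethyl)-1,3-dimethoxybenzene | COc1cc(CBr)cc(OC)c1OCc1ccccc1 | intermediate
5 | (S)-4-benzyloxazolidin-2-one | O=C1N[C@@H](Cc2ccccc2)CO1 | starting material
6 | pent-4-enoyl chloride | C=CCCC(Cl)=O | starting material
7 | N-lithio-(S)-4-benzyloxazolidin-2-one | [Li+].O=C1[N-][C@@H](Cc2ccccc2)CO1 | intermediate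
8 | (S)-4-benzyl-3-(pent-4-enoyl)oxazolidin-2-one | C=CCCC(=O)N1[C@@H](Cc2ccccc2)COC1=O | intermediate
9 | (S)-4-benzyl-3-[(Z)-1-[(dibutylboranyl)oxy]penta-1,4-dien-1-yl]oxazolidin-2-one | C=CC/C=C(\OB(CCCC)CCCC)N1[C@@H](Cc2ccccc2)COC1=O | intermediate
10 | O-dibutylboranyl derivative (boron aldolate) of 11 | C=CC[C@H](C(=O)N1[C@@H](Cc2ccccc2)COC1=O)[C@H](OB(CCCC)CCCC)c1cc(OC)c(OCc2ccccc2)c(OC)c1 | intermediate
11 | (S)-4-benzyl-3-[(S)-2-[(S)-[4-(benzyloxy)-3,5-dimethoxyphenyl](hydroxy)methyl]pent-4-enoyl]oxazolidin-2-one | C=CC[C@H](C(=O)N1[C@@H](Cc2ccccc2)COC1=O)[C@H](O)c1cc(OC)c(OCc2ccccc2)c(OC)c1 | intermediate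
12 | (S)-4-benzyl-3-[(S)-2-[(S)-[4-(benzyloxy)-3,5-dimethoxyphenyl][(triisopropylsilyl)oxy]methyl]pent-4-enoyl]oxazolidin-2-one | C=CC[C@H](C(=O)N1[C@@H](Cc2ccccc2)COC1=O)[C@H](O[Si](C(C)C)(C(C)C)C(C)C)c1cc(OC)c(OCc2ccccc2)c(OC)c1 | intermediate
13 | (R)-2-[(S)-[4-(benzyloxy)-3,5-dimethoxyphenyl][(triisopropylsilyl)oxy]methyl]pent-4-en-1-ol | C=CC[C@H](CO)[C@H](O[Si](C(C)C)(C(C)C)C(C)C)c1cc(OC)c(OCc2ccccc2)c(OC)c1 | intermediate
14 | (2R)-2-[(S)-[4-(benzyloxy)-3,5-dimethoxyphenyl][(triisopropylsilyl)oxy]methyl]pentane-1,4,5-triol (both C4 epimers) | OCC(O)C[C@H](CO)[C@H](O[Si](C(C)C)(C(C)C)C(C)C)c1cc(OC)c(OCc2ccccc2)c(OC)c1 | intermediate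
15 | (R)-3-[(S)-[4-(benzyloxy)-3,5-dimethoxyphenyl][(triisopropylsilyl)oxy]methyl]-4-hydroxybutanal | O=CC[C@H](CO)[C@H](O[Si](C(C)C)(C(C)C)C(C)C)c1cc(OC)c(OCc2ccccc2)c(OC)c1 | intermediate
16 | (4R)-4-[(S)-[4-(benzyloxy)-3,5-dimethoxyphenyl][(triisopropylsilyl)oxy]methyl]tetrahydrofuran-2-ol (both anomers) | OC1C[C@H](CO1)[C@H](O[Si](C(C)C)(C(C)C)C(C)C)c1cc(OC)c(OCc2ccccc2)c(OC)c1 | intermediate
17 | (R)-4-[(S)-[4-(benzyloxy)-3,5-dimethoxyphenyl][(triisopropylsilyl)oxy]methyl]dihydrofuran-2(3H)-one | O=C1C[C@H](CO1)[C@H](O[Si](C(C)C)(C(C)C)C(C)C)c1cc(OC)c(OCc2ccccc2)c(OC)c1 | intermediate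
18 | potassium (R)-4-[(S)-[4-(benzyloxy)-3,5-dimethoxyphenyl][(triisopropylsilyl)oxy]methyl]-4,5-dihydrofuran-2-olate | [K+].[O-]C1=C[C@H](CO1)[C@H](O[Si](C(C)C)(C(C)C)C(C)C)c1cc(OC)c(OCc2ccccc2)c(OC)c1 | intermediate
19 | (3R,4R)-3-[4-(benzyloxy)-3,5-dimethoxybenzyl]-4-[(S)-[4-(benzyloxy)-3,5-dimethoxyphenyl][(triisopropylsilyl)oxy]methyl]dihydrofuran-2(3H)-one | O=C1[C@H](Cc2cc(OC)c(OCc3ccccc3)c(OC)c2)[C@H](CO1)[C@H](O[Si](C(C)C)(C(C)C)C(C)C)c1cc(OC)c(OCc2ccccc2)c(OC)c1 | intermediate
20 | (2R,3R)-2-[4-(benzyloxy)-3,5-dimethoxybenzyl]-3-[(S)-[4-(benzyloxy)-3,5-dimethoxyphenyl][(triisopropylsilyl)oxy]methyl]butane-1,4-diol | COc1cc(C[C@@H](CO)[C@H](CO)[C@H](O[Si](C(C)C)(C(C)C)C(C)C)c2cc(OC)c(OCc3ccccc3)c(OC)c2)cc(OC)c1OCc1ccccc1 | intermediate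
21 | [(S)-[4-(benzyloxy)-3,5-dimethoxyphenyl][(3R,4R)-4-[4-(benzyloxy)-3,5-dimethoxybenzyl]tetrahydrofuran-3-yl]methoxy]triisopropylsilane | COc1cc(C[C@H]2COC[C@@H]2[C@H](O[Si](C(C)C)(C(C)C)C(C)C)c2cc(OC)c(OCc3ccccc3)c(OC)c2)cc(OC)c1OCc1ccccc1 | intermediate
22 | (S)-[4-(benzyloxy)-3,5-dimethoxyphenyl][(3R,4R)-4-[4-(benzyloxy)-3,5-dimethoxybenzyl]tetrahydrofuran-3-yl]methanol | COc1cc(C[C@H]2COC[C@@H]2[C@H](O)c2cc(OC)c(OCc3ccccc3)c(OC)c2)cc(OC)c1OCc1ccccc1 | intermediate
23 | (S)-(4-hydroxy-3,5-dimethoxyphenyl)[(3R,4R)-4-(4-hydroxy-3,5-dimethoxybenzyl)tetrahydrofuran-3-yl]methanol | COc1cc(C[C@H]2COC[C@@H]2[C@H](O)c2cc(OC)c(O)c(OC)c2)cc(OC)c1O | target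

**Totals**
Total step count: 14.
Longest linear sequence: 11 steps (steps 1, 5, 6, 7, 8, 9, 10, 11, 12, 13, 14; the branch through steps 4 and 5 is equally long).

**Three steps most likely to fail**

Step 10 (alkylation of 17 with 4). The hindered enolate may alkylate sluggishly or twice, and the electron-rich bromide is not very stable. The fallback sets out from 17 and comes back at 19. The lithium enolate of 17 (LiN(SiMe3)2, THF, −78 °C) is added to aldehyde 2 in an aldol reaction, again anti to the C4 substituent, to give the β-hydroxy lactone F1 (both carbinol epimers are carried on). Phenyl chlorothionoformate, pyridine and 4-(dimethylamino)pyridine in CH2Cl2 at 0 °C convert it into the O-phenyl thionocarbonate F2. Barton–McCombie deoxygenation (n-Bu3SnH, azobisisobutyronitrile, toluene, 90 °C) then removes the extra benzylic oxygen and gives 19 with the trans relationship already fixed.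

Step 12 (Mitsunobu closure of 20). Closure next to the bulky silyloxybenzyl group may be slow and the hydrazide may be alkylated instead. The fallback sets out from lactone 19 (bypassing diol 20) and comes back at 21. Reduction with i-Bu2AlH in CH2Cl2 at −78 °C gives the lactol F3. Et3SiH with BF3·OEt2 in CH2Cl2 at −78 °C reduces the derived oxocarbenium ion to the cyclic ether 21; the low temperature is needed so that the benzylic silyl ether does not ionise.

Step 14 (hydrogenolysis of 22). The electron-rich benzylic C–OH bond may be over-reduced. The fallback sets out from 21 and comes back at 23 with the two deprotections in reverse order. H2 with 10% Pd/C in EtOAc on 21 gives the bis-phenol silyl ether F4, in which the bulky silyl group shields the benzylic C–O bond from the catalyst. n-Bu4NF buffered with AcOH in THF then removes the silyl group to give 23.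

**Further compounds**
F1 | step 10 | β-hydroxy lactone (3S,4R)-3-[[4-(benzyloxy)-3,5-dimethoxyphenyl](hydroxy)methyl]-4-[(S)-[4-(benzyloxy)-3,5-dimethoxyphenyl][(triisopropylsilyl)oxy]methyl]dihydrofuran-2(3H)-one (both carbinol epimers) | O=C1[C@H](C(O)c2cc(OC)c(OCc3ccccc3)c(OC)c2)[C@H](CO1)[C@H](O[Si](C(C)C)(C(C)C)C(C)C)c1cc(OC)c(OCc2ccccc2)c(OC)c1
F2 | step 10 | O-phenyl thionocarbonate O-[[4-(benzyloxy)-3,5-dimethoxyphenyl][(3S,4R)-4-[(S)-[4-(benzyloxy)-3,5-dimethoxyphenyl][(triisopropylsilyl)oxy]methyl]-2-oxotetrahydrofuran-3-yl]methyl] O-phenyl carbonothioate | O=C1[C@H](C(OC(=S)Oc2ccccc2)c2cc(OC)c(OCc3ccccc3)c(OC)c2)[C@H](CO1)[C@H](O[Si](C(C)C)(C(C)C)C(C)C)c1cc(OC)c(OCc2ccccc2)c(OC)c1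
F3 | step 12 | lactol (3R,4R)-3-[4-(benzyloxy)-3,5-dimethoxybenzyl]-4-[(S)-[4-(benzyloxy)-3,5-dimethoxyphenyl][(triisopropylsilyl)oxy]methyl]tetrahydrofuran-2-ol (both anomers) | OC1[C@H](Cc2cc(OC)c(OCc3ccccc3)c(OC)c2)[C@H](CO1)[C@H](O[Si](C(C)C)(C(C)C)C(C)C)c1cc(OC)c(OCc2ccccc2)c(OC)c1
F4 | step 14 | bis-phenol silyl ether 4-[[(3R,4R)-4-[(S)-(4-hydroxy-3,5-dimethoxyphenyl)[(triisopropylsilyl)oxy]methyl]tetrahydrofuran-3-yl]methyl]-2,6-dimethoxyphenol | COc1cc(C[C@H]2COC[C@@H]2[C@H](O[Si](C(C)C)(C(C)C)C(C)C)c2cc(OC)c(O)c(OC)c2)cc(OC)c1O
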